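The daucane numbering used here is: C1 (angular C–CH3), C2 and C3 (CH2), C4 (isopropyl carbinol), C5 (ring-fusion CH), C6 (ester carbon), C7 (CH2), C8 (C(OH)CH3), C9 (CHOH), C10 (CH2). The route cuts C5–C1 and C9–C10. The key step exploits the 1,4-related oxygens on C6 and C9 across C7–C8(CH3) in the cycloheptane, which map onto a 5-methyl-3-oxidopyrylium, and the C1 methyl with C10, which map onto a methallyl alkene tethered to C4. One intramolecular (5+2) cycloaddition closes the cyclopentane and the oxygen-bridged cycloheptenone and sets C1, C5 and C9. The precursor is an Achmatowicz-derived 6-acetoxypyranone carrying the enantiopure tertiary C4 alcohol, left unprotected.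

Key step: step 9

Assumption: the furyl carbinol carbon made in step 3 (the later C5) and the anomeric carbon of the pyranones are carried as epimer mixtures, because both become sp2 in the oxidopyrylium; their SMILES carry no descriptor at these atoms.
Remark: names from compound 17 onward use the daucane numbering given above.

Step 1
Reactants: 1 (S)-2-hydroxy-3-methylbutanoic acid
Product: 2 (2S,5S)-2-tert-butyl-5-(propan-2-yl)-1,3-dioxolan-4-one (cis)
Conditions: t-BuCHO, TsOH·H2O (cat.), pentane, reflux with water separator; crystallization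
Reagents that add atoms: pivalaldehyde (2,2-dimethylpropanal), CC(C)(C)C=O
Why: Acid-catalysed acetalization with removal of water equilibrates to the cis-2,5-disubstituted dioxolanone, so the stereocentre of 1 fixes the new acetal centre as S (first half of the self-regeneration of stereocentres).

Step 2
Reactants: 3 4-bromofuran-2-carbaldehyde
Product: 4 4-methylfuran-2-carbaldehyde
Conditions: MeB(OH)2, Pd(dppf)Cl2 (cat.), K2CO3, 1,4-dioxane/H2O, 90 °C
Reagents that add atoms: methylboronic acid, CB(O)O
Why: Suzuki–Miyaura coupling of a heteroaryl bromide with methylboronic acid tolerates the aldehyde and creates no stereocentre.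

Step 3
Reactants: 2 (2S,5S)-2-tert-butyl-5-(propan-2-yl)-1,3-dioxolan-4-one; 4 4-methylfuran-2-carbaldehyde
Product: 6 (2S,5R)-2-tert-butyl-5-[hydroxy(4-methylfuran-2-yl)methyl]-5-(propan-2-yl)-1,3-dioxolan-4-one (both carbinol epimers), via lithium enolate 5 (not isolated)
Conditions: LiN(i-Pr)2, THF, −78 °C; then 4, −78 °C; AcOH quench
Reagents that add atoms: none
Why: Aldol addition of the dioxolanone enolate, in which the aldehyde is taken up on the face anti to the tert-butyl group, so that the new C–C bond takes the place of the former C–H with retention and fixes the quaternary carbinol (later C4) in the required sense.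

Step 4
Reactants: 6 (2S,5R)-2-tert-butyl-5-[hydroxy(4-methylfuran-2-yl)methyl]-5-(propan-2-yl)-1,3-dioxolan-4-one
Product: 7 (2S)-1-(4-methylfuran-2-yl)-2-(propan-2-yl)propane-1,2,3-triol (both C1 epimers)
Conditions: LiAlH4, THF, 0 °C → rt
Reagents that add atoms: none
Why: Hydride reduction of the lactone carbonyl (ester to primary alcohol) collapses the acetal and frees the tertiary hydroxyl without touching the quaternary stereocentre.

Step 5
Reactants: 7 (2S)-1-(4-methylfuran-2-yl)-2-(propan-2-yl)propane-1,2,3-triol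
Product: 9 (4-methylfuran-2-yl)[(2S)-2-(propan-2-yl)oxiran-2-yl]methanol (both carbinol epimers), via primary tosylate 8 (not isolated)
Conditions: TsCl, Et3N, Bu2SnO (cat.), CH2Cl2, 0 °C; then K2CO3, MeOH, rt
Reagents that add atoms: none
Why: Stannylene-mediated sulfonylation should pick the primary hydroxyl of the triol, and the neighbouring tertiary alkoxide then closes the oxirane by intramolecular Williamson etherification, the C–O bond at the stereocentre staying intact.

Step 6
Reactants: 9 (4-methylfuran-2-yl)[(2S)-2-(propan-2-yl)oxiran-2-yl]methanol; 10 2-methylallylmagnesium chloride (solution in THF)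
Product: 11 (2R)-5-methyl-1-(4-methylfuran-2-yl)-2-(propan-2-yl)hex-5-ene-1,2-diol (both C1 epimers)
Conditions: 10 (3.5 equiv), CuI (10 mol %), THF, −40 → 0 °C; aq. NH4Cl
Reagents that add atoms: none
Why: Copper-catalysed Grignard opening of a 2,2-disubstituted oxirane takes place by SN2 attack at the free CH2, which joins C3 to C2 and leaves the tertiary carbinol centre unchanged (the symmetric methallyl unit excludes allylic isomers).

Step 7
Reactants: 11 (2R)-5-methyl-1-(4-methylfuran-2-yl)-2-(propan-2-yl)hex-5-ene-1,2-diol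
Product: 14 6-hydroxy-2-[(3R)-3-hydroxy-2,6-dimethylhept-6-en-3-yl]-5-methyl-2H-pyran-3(6H)-one (ring C2/C6 epimers), via endoperoxide 12 (not isolated), via keto enal 13 (not isolated)
Conditions: O2, hν (visible), tetraphenylporphyrin (cat.), CH2Cl2, −78 °C; then Me2S, −78 °C → rt
Reagents that add atoms: dioxygen, O=O
Why: Achmatowicz rearrangement run with singlet oxygen, which the electron-rich furan takes up by (4+2) addition far faster than the 1,1-disubstituted alkene reacts, after which sulfide reduction gives the cis keto enal and the secondary hydroxyl closes the pyranone hemiacetal.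

Step 8
Reactants: 14 6-hydroxy-2-[(3R)-3-hydroxy-2,6-dimethylhept-6-en-3-yl]-5-methyl-2H-pyran-3(6H)-one
Product: 15 6-acetoxy-2-[(3R)-3-hydroxy-2,6-dimethylhept-6-en-3-yl]-5-methyl-2H-pyran-3(6H)-one (ring C2/C6 epimers)
Conditions: Ac2O, pyridine, DMAP (cat.), CH2Cl2, 0 °C
Reagents that add atoms: acetic anhydride, CC(=O)OC(C)=O
Why: Acylation of the hemiacetal hydroxyl is fast, whereas the tertiary hydroxyl flanked by the isopropyl group and the ring is too hindered to react, so the ionizable acetate is obtained without a protecting group.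

Step 9
Reactants: 15 6-acetoxy-2-[(3R)-3-hydroxy-2,6-dimethylhept-6-en-3-yl]-5-methyl-2H-pyran-3(6H)-one
Product: 17 (1R,4R,5S,9S)-5,9-epoxy-4-hydroxydauc-7-en-6-one (C5–O–C9 oxygen-bridged hydroazulenone), via oxidopyrylium betaine 16 (not isolated)
Conditions: Et3N (3 equiv), MeCN (0.01 M), 60 °C
Reagents that add atoms: none
Why: Triethylamine removes the proton on the carbon between the ring oxygen and the ketone while acetate leaves, which gives the 3-oxidopyrylium betaine 16, and its two carbons next to the ring oxygen (later C5 and C9) add suprafacially and in one thermally allowed step to the tethered C1=C10 alkene. The closest known reaction type is the intramolecular 3-oxidopyrylium–alkene (5+2) cycloaddition of Achmatowicz-derived acetoxypyranones that carry a three-atom tether on the carbinol carbon. The cyclopentane closes through C5–C1 bond formation across the C4–C3–C2 tether (5-exo with respect to the alkene), and the cycloheptenone closes through C9–C10 bond formation in the same event, the former pyran oxygen remaining as the C5–O–C9 bridge. C5 and C9 are set together by the pyrylium face that the alkene reaches, and this face is fixed by C4: the hydroxyl can hydrogen-bond to the oxido oxygen and the larger isopropyl group then lies on the side of the unsubstituted ring oxygen, which leaves only one face for the tether; C1 is set by the tether itself, which can only span the exo position, so the methyl group ends up endo and trans to the oxygen bridge. The step needs facial selectivity with respect to C4, secured by the hydrogen bond and the size difference between hydroxyl and isopropyl, and it needs cycloaddition to outrun ylide dimerization, secured by high dilution and the entropic advantage of the tether, while regiochemistry is dictated by the tether length.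

Step 10
Reactants: 17 (1R,4R,5S,9S)-5,9-epoxy-4-hydroxydauc-7-en-6-one
Product: 19 (1R,4R,5R,9S)-4,9-dihydroxydauc-7-en-6-one (trans-fused), via samarium dienolate 18 (not isolated)
Conditions: SmI2 (2.2 equiv), THF/MeOH, −78 °C
Reagents that add atoms: none
Why: Reductive cleavage of an α-alkoxy ketone by SmI2, in which electron transfer to the carbonyl expels the bridge oxygen from C5 and methanol protonates the resulting enolate at C5 on the face that the oxygen has just left, giving the trans ring fusion, which should also be the more stable epimer because C6 then lies cis to the C4 hydroxyl and not to the isopropyl group.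

Step 11
Reactants: 19 (1R,4R,5R,9S)-4,9-dihydroxydauc-7-en-6-one
Product: 20 (1R,4R,5R,9S)-9-(tert-butyldimethylsilyloxy)-4-hydroxydauc-7-en-6-one
Conditions: TBSCl, imidazole, DMAP (cat.), DMF, rt
Reagents that add atoms: tert-butyldimethylsilyl chloride, CC(C)(C)[Si](C)(C)Cl
Why: Silylation with TBSCl and imidazole reaches the secondary allylic hydroxyl only, the tertiary C4 hydroxyl being inert, and installs the bulky group that is to shield the upper face of the C7=C8 bond.

Step 12
Reactants: 20 (1R,4R,5R,9S)-9-(tert-butyldimethylsilyloxy)-4-hydroxydauc-7-en-6-one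
Product: 21 (1R,4R,5R,7R,8S,9S)-9-(tert-butyldimethylsilyloxy)-7,8-epoxy-4-hydroxydaucan-6-one
Conditions: dimethyldioxirane (acetone solution, excess), CH2Cl2, 0 °C → rt
Reagents that add atoms: dimethyldioxirane, CC1(C)OO1
Why: Dioxirane epoxidation of an enone runs without base, so that neither C5 nor the β-hydroxy ketone is put at risk, and should occur on the face anti to the adjacent silyloxy group at C9, which places the new C8–O bond trans to the C9–O bond.

Step 13
Reactants: 21 (1R,4R,5R,7R,8S,9S)-9-(tert-butyldimethylsilyloxy)-7,8-epoxy-4-hydroxydaucan-6-one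
Product: 23 (1R,4R,5R,8S,9S)-9-(tert-butyldimethylsilyloxy)-4,8-dihydroxydaucan-6-one, via samarium enolate 22 (not isolated)
Conditions: SmI2 (2.5 equiv), THF/MeOH, −90 °C
Reagents that add atoms: none
Why: Reductive opening of an α,β-epoxy ketone by SmI2 breaks only the C7–O bond next to the carbonyl, so C7 becomes CH2 and the tertiary alcohol at C8 keeps the configuration set in step 12.

Step 14
Reactants: 23 (1R,4R,5R,8S,9S)-9-(tert-butyldimethylsilyloxy)-4,8-dihydroxydaucan-6-one
Product: 24 (1R,4R,5S,6S,8S,9S)-9-(tert-butyldimethylsilyloxy)daucane-4,6,8-triol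
Conditions: Me4NBH(OAc)3, MeCN/AcOH, −20 °C → rt
Reagents that add atoms: none
Why: Evans–Saksena reduction, in which the acetoxyborohydride exchanges an acetate for a tertiary hydroxyl and delivers hydride internally from the lower face, which carries both the C8 and the C4 hydroxyl, so that the C6 hydroxyl is formed anti to the C8 hydroxyl.

Step 15
Reactants: 24 (1R,4R,5S,6S,8S,9S)-9-(tert-butyldimethylsilyloxy)daucane-4,6,8-triol; 25 4-(benzyloxy)benzoyl chloride
Product: 26 (1R,4R,5S,6S,8S,9S)-9-(tert-butyldimethylsilyloxy)-4,8-dihydroxydaucan-6-yl 4-(benzyloxy)benzoate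
Conditions: Et3N, DMAP, CH2Cl2, rt → 40 °C
Reagents that add atoms: none
Why: Acylation by an acid chloride under DMAP catalysis can reach only the secondary C6 hydroxyl, since the hydroxyls at C4 and C8 are tertiary and that at C9 is silylated.

Step 16
Reactants: 26 (1R,4R,5S,6S,8S,9S)-9-(tert-butyldimethylsilyloxy)-4,8-dihydroxydaucan-6-yl 4-(benzyloxy)benzoate
Product: 27 (1R,4R,5S,6S,8S,9S)-4,8,9-trihydroxydaucan-6-yl 4-(benzyloxy)benzoate
Conditions: Bu4NF, AcOH, THF, rt → 45 °C
Reagents that add atoms: none
Why: Fluoride-induced cleavage of the silyl ether, buffered by acetic acid so that the aryl ester neither migrates nor is cleaved.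

Step 17
Reactants: 27 (1R,4R,5S,6S,8S,9S)-4,8,9-trihydroxydaucan-6-yl 4-(benzyloxy)benzoate
Product: 28 (1R,4R,5S,6S,8S,9S)-4,8,9-trihydroxydaucan-6-yl 4-hydroxybenzoate (target)
Conditions: H2 (1 atm), Pd/C, EtOAc/EtOH, rt
Reagents that add atoms: none
Why: Hydrogenolysis of the benzyl aryl ether over palladium frees the phenol under neutral conditions, and no other reducible group is left in the molecule.

Compound list
1 | (S)-2-hydroxy-3-methylbutanoic acid | CC(C)[C@H](O)C(O)=O | starting material
2 | (2S,5S)-2-tert-butyl-5-(propan-2-yl)-1,3-dioxolan-4-one (cis) | CC(C)[C@@H]1O[C@H](C(C)(C)C)OC1=O | intermediate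
3 | 4-bromofuran-2-carbaldehyde | O=Cc1cc(Br)co1 | starting material
4 | 4-methylfuran-2-carbaldehyde | O=Cc1cc(C)co1 | intermediate
5 | lithium (2S)-2-tert-butyl-5-(propan-2-yl)-1,3-dioxol-4-olate (enolate of 2) | CC(C)C1=C([O-])O[C@@H](C(C)(C)C)O1.[Li+] | intermediate (not isolated)
6 | (2S,5R)-2-tert-butyl-5-[hydroxy(4-methylfuran-2-yl)methyl]-5-(propan-2-yl)-1,3-dioxolan-4-one, both carbinol epimers | CC(C)[C@]1(C(O)c2cc(C)co2)O[C@H](C(C)(C)C)OC1=O | intermediate
7 | (2S)-1-(4-methylfuran-2-yl)-2-(propan-2-yl)propane-1,2,3-triol, both C1 epimers | CC(C)[C@](O)(CO)C(O)c1cc(C)co1 | intermediate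
8 | (2S)-2,3-dihydroxy-3-(4-methylfuran-2-yl)-2-(propan-2-yl)propyl 4-methylbenzenesulfonate | CC(C)[C@](O)(COS(=O)(=O)c1ccc(C)cc1)C(O)c2cc(C)co2 | intermediate (not isolated)
9 | (4-methylfuran-2-yl)[(2S)-2-(propan-2-yl)oxiran-2-yl]methanol, both carbinol epimers | CC(C)[C@]1(CO1)C(O)c2cc(C)co2 | intermediate
10 | 2-methylallylmagnesium chloride (solution in THF) | CC(=C)C[Mg]Cl | starting material
11 | (2R)-5-methyl-1-(4-methylfuran-2-yl)-2-(propan-2-yl)hex-5-ene-1,2-diol, both C1 epimers | CC(C)[C@](O)(CCC(C)=C)C(O)c1cc(C)co1 | intermediate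
12 | (2R)-5-methyl-1-(5-methyl-2,3,7-trioxabicyclo[2.2.1]hept-5-en-1-yl)-2-(propan-2-yl)hex-5-ene-1,2-diol (furan endoperoxide of 11) | CC(C)[C@](O)(CCC(C)=C)C(O)C12OOC(O1)C(C)=C2 | intermediate (not isolated)
13 | (2Z,6R)-5,6-dihydroxy-2,9-dimethyl-4-oxo-6-(propan-2-yl)deca-2,9-dienal | CC(C)[C@](O)(CCC(C)=C)C(O)C(=O)/C=C(C)\C=O | intermediate (not isolated)
14 | 6-hydroxy-2-[(3R)-3-hydroxy-2,6-dimethylhept-6-en-3-yl]-5-methyl-2H-pyran-3(6H)-one | CC(C)[C@](O)(CCC(C)=C)C1OC(O)C(C)=CC1=O | intermediate
15 | 6-acetoxy-2-[(3R)-3-hydroxy-2,6-dimethylhept-6-en-3-yl]-5-methyl-2H-pyran-3(6H)-one | CC(C)[C@](O)(CCC(C)=C)C1OC(OC(C)=O)C(C)=CC1=O | intermediate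
16 | 2-[(3R)-3-hydroxy-2,6-dimethylhept-6-en-3-yl]-5-methylpyrylium-3-olate | CC(C)[C@](O)(CCC(C)=C)c1[o+]cc(C)cc1[O-] | intermediate (not isolated)
17 | (1R,4R,5S,9S)-5,9-epoxy-4-hydroxydauc-7-en-6-one | CC(C)[C@]1(O)CC[C@]2(C)C[C@@H]3O[C@@]21C(=O)C=C3C | intermediate
18 | bis(diiodosamarium) C6-dienolate C9-alkoxide formed from 17 | CC(C)[C@]1(O)CC[C@]2(C)C[C@H](O[Sm](I)I)C(C)=CC(O[Sm](I)I)=C21 | intermediate (not isolated)
19 | (1R,4R,5R,9S)-4,9-dihydroxydauc-7-en-6-one | CC(C)[C@]1(O)CC[C@]2(C)C[C@H](O)C(C)=CC(=O)[C@H]21 | intermediate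
20 | (1R,4R,5R,9S)-9-(tert-butyldimethylsilyloxy)-4-hydroxydauc-7-en-6-one | CC(C)[C@]1(O)CC[C@]2(C)C[C@H](O[Si](C)(C)C(C)(C)C)C(C)=CC(=O)[C@H]21 | intermediate
21 | (1R,4R,5R,7R,8S,9S)-9-(tert-butyldimethylsilyloxy)-7,8-epoxy-4-hydroxydaucan-6-one | CC(C)[C@]1(O)CC[C@]2(C)C[C@H](O[Si](C)(C)C(C)(C)C)[C@@]3(C)O[C@H]3C(=O)[C@H]21 | intermediate
22 | bis(diiodosamarium) C6-enolate C8-alkoxide formed from 21 | CC(C)[C@]1(O)CC[C@]2(C)C[C@H](O[Si](C)(C)C(C)(C)C)[C@@](C)(O[Sm](I)I)C=C(O[Sm](I)I)[C@H]21 | intermediate (not isolated)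
23 | (1R,4R,5R,8S,9S)-9-(tert-butyldimethylsilyloxy)-4,8-dihydroxydaucan-6-one | CC(C)[C@]1(O)CC[C@]2(C)C[C@H](O[Si](C)(C)C(C)(C)C)[C@@](C)(O)CC(=O)[C@H]21 | intermediate
24 | (1R,4R,5S,6S,8S,9S)-9-(tert-butyldimethylsilyloxy)daucane-4,6,8-triol | CC(C)[C@]1(O)CC[C@]2(C)C[C@H](O[Si](C)(C)C(C)(C)C)[C@@](C)(O)C[C@H](O)[C@H]21 | intermediate
25 | 4-(benzyloxy)benzoyl chloride | O=C(Cl)c1ccc(OCc2ccccc2)cc1 | starting material
26 | (1R,4R,5S,6S,8S,9S)-9-(tert-butyldimethylsilyloxy)-4,8-dihydroxydaucan-6-yl 4-(benzyloxy)benzoate | CC(C)[C@]1(O)CC[C@]2(C)C[C@H](O[Si](C)(C)C(C)(C)C)[C@@](C)(O)C[C@H](OC(=O)c3ccc(OCc4ccccc4)cc3)[C@H]21 | intermediate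
27 | (1R,4R,5S,6S,8S,9S)-4,8,9-trihydroxydaucan-6-yl 4-(benzyloxy)benzoate | CC(C)[C@]1(O)CC[C@]2(C)C[C@H](O)[C@@](C)(O)C[C@H](OC(=O)c3ccc(OCc4ccccc4)cc3)[C@H]21 | intermediate
28 | (1R,4R,5S,6S,8S,9S)-4,8,9-trihydroxydaucan-6-yl 4-hydroxybenzoate, that is (3R,3aS,4S,6S,7S,8aR)-3,6,7-trihydroxy-6,8a-dimethyl-3-(propan-2-yl)decahydroazulen-4-yl 4-hydroxybenzoate | CC(C)[C@]1(O)CC[C@]2(C)C[C@H](O)[C@@](C)(O)C[C@H](OC(=O)c3ccc(O)cc3)[C@H]21 | target

Total step count: 17. Longest linear sequence: 16 steps (step 1, then steps 3 to 17, counted from 1).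

Steps most likely to fail

Step 9. The free tertiary hydroxyl may capture the ionized pyranone as an internal ketal or fail to steer the tether to one face, and ylide dimerization may outrun addition to the hindered 1,1-disubstituted alkene. The fallback sets out from 15: the C4 hydroxyl would be masked with N-(trimethylsilyl)imidazole to give the trimethylsilyl ether of the acetoxypyranone F1. The same base-induced cycloaddition would then rest on size alone (isopropyl larger than trimethylsilyloxy, hence again on the ring-oxygen side) and should give the silylated cycloadduct F2. HF·pyridine in THF would then return the route to 17.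

Step 10. Electron transfer into the conjugated enone may break the bridge on its other side (C9–O, in the vinylogous sense) or reduce the C7=C8 bond, and protonation at C5 may occur on both faces. The fallback sets out from 17: hydrogenation (H2, Pd/C, EtOAc) from the face of the oxygen bridge would give the saturated oxygen-bridged ketone F3, in which SmI2 can break only the C5–O bond next to the carbonyl, giving the saturated hydroxy ketone F4. Silylation (TBSCl, imidazole) would give its silyl ether F5. Dehydrogenation with IBX in DMSO can desaturate only toward C7–C8, because the other carbons on C5 are quaternary, and would come back to the route at 20. In either variant C5 remains next to the ketone and can be equilibrated by mild base toward the trans-fused epimer.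

Step 12. Oxygen transfer to the hindered, electron-poor trisubstituted alkene may be slow, or the facial bias of the silyloxy group may be insufficient. The fallback sets out from 20: copper-catalysed conjugate borylation (B2pin2, CuCl, NaOt-Bu, bis(2-diphenylphosphinophenyl) ether, MeOH, THF) anti to the silyloxy group would give the β-boryl ketone F6. Oxidation with NaBO3 in THF/H2O proceeds with retention and would come back to the route at 23, so that step 13 is bypassed.

Further compounds
F1 | step 9 | 6-acetoxy-2-[(3R)-2,6-dimethyl-3-(trimethylsilyloxy)hept-6-en-3-yl]-5-methyl-2H-pyran-3(6H)-one | CC(C)[C@](O[Si](C)(C)C)(CCC(C)=C)C1OC(OC(C)=O)C(C)=CC1=O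
F2 | step 9 | (1R,4R,5S,9S)-5,9-epoxy-4-(trimethylsilyloxy)dauc-7-en-6-one | CC(C)[C@]1(O[Si](C)(C)C)CC[C@]2(C)C[C@@H]3O[C@@]21C(=O)C=C3C
F3 | step 10 | (1R,4R,5S,8S,9S)-5,9-epoxy-4-hydroxydaucan-6-one | CC(C)[C@]1(O)CC[C@]2(C)C[C@@H]3O[C@@]21C(=O)C[C@@H]3C
F4 | step 10 | (1R,4R,5R,8S,9S)-4,9-dihydroxydaucan-6-one | CC(C)[C@]1(O)CC[C@]2(C)C[C@H](O)[C@@H](C)CC(=O)[C@H]21
F5 | step 10 | (1R,4R,5R,8S,9S)-9-(tert-butyldimethylsilyloxy)-4-hydroxydaucan-6-one | CC(C)[C@]1(O)CC[C@]2(C)C[C@H](O[Si](C)(C)C(C)(C)C)[C@@H](C)CC(=O)[C@H]21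
F6 | step 12 | (1R,4R,5R,8R,9S)-9-(tert-butyldimethylsilyloxy)-4-hydroxy-8-(4,4,5,5-tetramethyl-1,3,2-dioxaborolan-2-yl)daucan-6-one | CC(C)[C@]1(O)CC[C@]2(C)C[C@H](O[Si](C)(C)C(C)(C)C)[C@@](C)(B3OC(C)(C)C(C)(C)O3)CC(=O)[C@H]21
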